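Four set-ups bring the same charges of X and G together in different ways, and the question is which of them leaves the most X.G.

| flask | X | G | time | remark |
|---|---|---|---|---|
| cedar | 0.050 M | 0.0525 M (fed, over 40.0 h) | 50 h | all but G at the start; G goes in evenly over 40.0 h, the run ends at 50 h |
| elm | 0.050 M | 0.0525 M |  | one stirred flow tank at steady state, fed with the mixture as stated, mean residence time 50 h |
| ash | 0.050 M | 0.0525 M | 50 h | a closed flask charged with all of it at once and left for 50 h |
| birch | 0.050 M (fed, over 40.0 h) | 0.0525 M | 50 h | a stirred flask in which X is dosed at a steady rate over 40.0 h without added volume, worked up at 50 h |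

- the set-up with the highest amount of X.G at the outlet or at the end, in percent of the X put in ("none" if the first two lie within 2 percentage points) (cedar / elm / ash / birch / none)
- amount of X.G at the outlet or at the end, in percent of the X put in, cedar
- amount of X.G at the outlet or at the end, in percent of the X put in, elm
- amount of X.G at the outlet or at the end, in percent of the X put in, ash
- amount of X.G at the outlet or at the end, in percent of the X put in, birch

- a doubled species enters its step squared and goes two at a time
- the stated concentrations are those of everything mixed, before any reaction; amounts are the same in each set-up
- the feed brings no volume worth counting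
- run time (cedar): 50 h

X and G join reversibly to X.G and to E, G decays slowly to Q, and G also pairs with itself to G2 at a rate that goes with free G squared. Free G is therefore the concentration to follow, and the reckoning starts from one time:

1 / (2 × 2.27 L mol⁻¹ h⁻¹ × 0.0525 M) = 4.20 h

This is the pairing clock, the second-order first half-life of free G at its full charge by the pairing step by itself.

In the first instants of birch, G stands at full charge and X arrives over 40.0 h, a far longer time than the clock. G pairs at 0.0125 M h⁻¹ while X comes in at 1.25 mM h⁻¹. In cedar, arriving G meets the full charge of X, and its forward capture half-life by the two binding steps is: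

ln(2) / ((20.8 L mol⁻¹ h⁻¹ + 12.5 L mol⁻¹ h⁻¹) × 0.050 M) = 0.416 h

That is shorter than the clock. In ash, binding also runs ahead of pairing, with forward half-lives of X of 0.63 h and 1.1 h, while decay to Q is slower, at 110 h.

In ash, as an estimate for the hours after binding has caught up and with no G yet counted as lost to pairing, X and G taken as equal and the two binding constants added put free G near 0.0155 M. The clock at that free G lengthens to 14.2 h, which is still inside the run, so pairing goes on and free G falls below this estimate. In birch, pairing without any capture by X takes this share of G by 5.00 h:

(t / clock) / (1 + t / clock) = 54.4 %

That makes 0.0143 M of G2, with 12.5 % of X dosed.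

Towards the end, pairing continues and bound forms can fall back as free G goes, with 69.9 % of the bound X held as X.G at equilibrium. This reckoning therefore puts birch below ash, on the shorter clock, and it places neither cedar nor elm and commits to no figures for X.G.

The forecast gave 40 % for cedar, 36.1 % for elm, 31 % for ash and 17.5 % for birch, with cedar best, holding that “dosing X into a full charge of G is worst because G dimerises before X arrives”.

The simulation gives 40.1 % for cedar, 36.1 % for elm, 31.9 % for ash and 16.1 % for birch, so cedar is best.

    X + G ⇌ X.G (K1 = 100 L mol⁻¹, k1 = 20.8 L mol⁻¹ h⁻¹)
    X + G ⇌ E (K2 = 43 L mol⁻¹, k2 = 12.5 L mol⁻¹ h⁻¹)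
    G → Q (k3 = 0.00657 h⁻¹)
    2 G → G2 (k4 = 2.27 L mol⁻¹ h⁻¹)

The main reason for the X.G missing in cedar is the falling back of X.G to X + G: without that way back, cedar ends at 91.8 % instead of 40.1 %, which is 86 % of what is missing. Pairing is part of what holds birch down: without that step, X.G in birch ends at 44.4 % instead of 16.1 %. The clock of 4.20 h gave 0.0143 M of G2 at 5.00 h, and birch reads 0.0132 M then, 73 % of its pairing turnover. The neighbour of birch charged with 0.21 M of G runs on a clock of 1.05 h, and the same rule gives 0.103 M of G2 by 50 h. That neighbour ends with 0.0947 M of G2 and X.G at 18.7 %.

The rate constants are assumed; the flask was simulated.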